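Each unit of starting material that opens gives one unit of open intermediate, and the two nucleophiles compete for it, the first giving target and the second other capture product.

all flasks: second nucleophile 0.144 M

|  | starting material | first nucleophile | capture agent | remark | time |
|---|---|---|---|---|---|
| delta | 0.12 M | 0.060 M | 0.036 M | run made earlier |  |
| alpha | 0.12 M | 0.24 M | 0.036 M | run made earlier |  |
| eta | 0.24 M | 0.12 M | 0.036 M | run made earlier |  |
| flask | 0.12 M | 0.120 M | 0.0360 M |  | 50 min |

- delta (time / min: target / %, starting material / %): 0.500: 26.1, 8.7; 1.00: 27.9, 2.0; 2.50: 22.8, 1.2; 5.00: 24.0, 0; 10.0: 23.3, 0; 25.0: 20.4, 1.8; 50.0: 20.6, 0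
- alpha (time / min: target / %, starting material / %): 0.500: 55.5, 4.4; 1.00: 56.1, 0.6; 2.50: 55.7, 0; 5.00: 51.5, 0.5; 10.0: 47.6, 0.5; 25.0: 46.6, 0.1; 50.0: 48.0, 0
- eta (time / min: target / %, starting material / %): 0.500: 40.3, 5.5; 1.50: 43.3, 0.1; 5.00: 37.4, 0.5; 15.0: 35.4, 0; 50.0: 35.0, 0.4

(standard deviation of a reading: 1 percentage point)

- reactions considered so far: starting material -> open intermediate; first nucleophile + open intermediate -> target; second nucleophile + open intermediate -> other capture product; open intermediate + capture agent -> trapped intermediate; target <-> isomer of the product

* the best time, 50 min at the latest, for target
* the amount of target, in percent of the starting material charged, at that time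

We count charges as fractions of the starting material charged and, as an assumption, set the capture agent's share at nil. The ratio of target to other capture product is then a factor times the ratio of the two nucleophiles at their mean amounts over the conversion. The highest target readings give 0.901 for delta, 0.729 for alpha and 0.853 for eta, so we carry their mean, 0.827, as our reading of the selectivity factor, first nucleophile's rate constant over second's.

The flask holds 1.00 of first and 1.20 of second nucleophile, so its opening share of target is 40.8 %. The earliest starting material readings give a decay constant of 5.64 min⁻¹, so by our reckoning target in the flask starts at a slope of 2.30 min⁻¹ of the charge and bends near 0.177 min. Mean amounts move the share to 42.1 %, and the mean costs little: the exact ratio of logarithms for those amounts returns 0.832 for the factor.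

Alpha's fall towards its last reading gives a relaxation constant of 0.210 min⁻¹, and last over highest readings average 80.1 %. We therefore read the forward step from target to isomer of the product as 0.0418 min⁻¹, far slower than the opening. In our reckoning the flask's fading inflow meets this loss at 0.869 min, with 40.9 % of the charge as target, and the curve then runs down to about 32.8 %.

The forecast puts the peak “just after conversion finishes”, at 1 min with 41 %, a little later than our time.

The simulated flask peaks at 0.897 min with 41.1 %. Target plus isomer of the product there comes to 42.5 % against our mean share of 42.1 %, with 0.113 % trapped intermediate, and target in the flask stands at 33.4 % after 50.0 min.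

    starting material → open intermediate (k = 0.0937 s⁻¹)
    first nucleophile + open intermediate → target (k = 8.32 L mol⁻¹ s⁻¹)
    second nucleophile + open intermediate → other capture product (k = 9.64 L mol⁻¹ s⁻¹)
    open intermediate + capture agent → trapped intermediate (k = 0.0567 L mol⁻¹ s⁻¹)
    target ⇌ isomer of the product (K = 0.280, k = 7.83 × 10⁻⁴ s⁻¹)

In the neighbour charged with 0.48 M of first nucleophile, which is 4.00 of the charge, the same factor gives an opening share of 73.4 % and a mean share of 73.8 %. The same loss then gives a peak of 71.7 % and a level of 57.4 %. The simulated neighbour peaks at 71.7 % and ends with 58.2 % of target.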